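**Retrosynthetic overview**
- The acetyl group is unveiled last by oxidation of a 1-hydroxyethyl group; the 3-acyltetramic acid comes from a Lacey–Dieckmann closure of a macrocyclic β-keto lactam.
- The 16-membered lactam is closed by intramolecular trapping of an acylketene (from a dioxinone) by the α-amine of an L-ornithine ester whose δ-amine already carries the Z-enoyl arm.
- The two arms come from a ring aldehyde (E-selective Horner–Wadsworth–Emmons with a dioxinone phosphonate) and a thioester (Fukuyama reduction, then Ando Z-olefination).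
- Ring C is closed by an amine-catalysed reductive Michael cyclisation of an enal onto an enethioate.
- Rings A and B are formed together by an intramolecular Diels–Alder reaction of an (E,E,E)-trienal whose two tether stereocentres come from a chelated dianionic Claisen rearrangement of (Z)-crotyl (S)-3-hydroxybutanoate. Ring order: A and B, then C, then macrolactam, then tetramic acid.

Assumption: compounds 1, 2, 15, 18, 22, 25, 26 and 30 are bought as such, and the target is handled as the enol tautomer written in its SMILES.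

**Route**

Step 1
Reactants: 1 ethyl (3S)-3-hydroxybutanoate; 2 (2Z)-but-2-en-1-ol
Product: 3 (2Z)-but-2-en-1-yl (3S)-3-hydroxybutanoate
Conditions: Ti(OEt)4 (10 mol%), 2 (3 equiv), toluene, 100 °C, EtOH distilled off
Reagents that add atoms: none
Why: Titanate-catalysed transesterification swaps ethanol for the allylic alcohol without touching the carbinol stereocentre or the Z alkene.

Step 2
Reactants: 3 (2Z)-but-2-en-1-yl (3S)-3-hydroxybutanoate
Product: 7 (2S,3R)-3-methyl-2-[(1S)-1-(triethylsilyloxy)ethyl]pent-4-enoic acid, via chelated dilithium enolate alkoxide 4 (not isolated), via dilithium carboxylate alkoxide 5 (not isolated), via bis(triethylsilyl) ester ether 6 (not isolated)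
Conditions: LiN(iPr)2 (2.3 equiv), THF, −78 → 60 °C; then Et3SiCl (3 equiv), 0 °C → rt; then K2CO3 (cat.), MeOH, 0 °C
Reagents that add atoms: chlorotriethylsilane, CC[Si](Cl)(CC)CC
Why: Dianionic Ireland–Claisen rearrangement, in which the lithium chelate fixes the enolate geometry and directs bond formation anti to the carbinol oxygen (Fráter–Seebach sense) while the chair transition state with the Z-crotyl unit places the hydroxyethyl and methyl groups anti (2S,3R); the alkoxide is silylated in the same flask and the silyl ester is methanolysed.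

Step 3
Reactants: 7 (2S,3R)-3-methyl-2-[(1S)-1-(triethylsilyloxy)ethyl]pent-4-enoic acid
Product: 8 (2R,3R)-3-methyl-2-[(1S)-1-(triethylsilyloxy)ethyl]pent-4-en-1-ol
Conditions: LiAlH4, Et2O, 0 °C → rt
Reagents that add atoms: none
Why: Hydride reduction of the acid to the primary alcohol leaves the silyl ether, the alkene and all stereocentres untouched.

Step 4
Reactants: 8 (2R,3R)-3-methyl-2-[(1S)-1-(triethylsilyloxy)ethyl]pent-4-en-1-ol
Product: 9 (2S,3R)-3-methyl-2-[(1S)-1-(triethylsilyloxy)ethyl]pent-4-enal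
Conditions: Dess–Martin periodinane, pyridine, CH2Cl2, 0 °C → rt; used crude
Reagents that add atoms: none
Why: Buffered Dess–Martin oxidation gives the α-branched aldehyde without epimerisation.

Step 5
Reactants: 9 (2S,3R)-3-methyl-2-[(1S)-1-(triethylsilyloxy)ethyl]pent-4-enal
Product: 10 (1E,3R,4R)-1-iodo-4-methyl-3-[(1S)-1-(triethylsilyloxy)ethyl]hexa-1,5-diene
Conditions: CHI3, CrCl2, THF/dioxane, 0 °C → rt
Reagents that add atoms: iodoform, IC(I)I
Why: Takai olefination gives the E-vinyl iodide under non-basic conditions, so the α-stereocentre is kept.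

Step 6
Reactants: 10 (1E,3R,4R)-1-iodo-4-methyl-3-[(1S)-1-(triethylsilyloxy)ethyl]hexa-1,5-diene
Product: 12 (3R,4R,5E)-6-iodo-3-methyl-4-[(1S)-1-(triethylsilyloxy)ethyl]hex-5-en-1-ol, via B-alkyl-9-BBN adduct 11 (not isolated)
Conditions: 9-BBN, THF, 0 °C → rt; then H2O2, aq NaOH, 0 °C
Reagents that add atoms: 9-borabicyclo[3.3.1]nonane, B1C2CCCC1CCC2 (its atoms stay only in 11); hydrogen peroxide, OO
Why: Hydroboration–oxidation with the bulky borane is anti-Markovnikov and selective for the monosubstituted alkene over the iodoalkene.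

Step 7
Reactants: 12 (3R,4R,5E)-6-iodo-3-methyl-4-[(1S)-1-(triethylsilyloxy)ethyl]hex-5-en-1-ol
Product: 14 (2E,5R,6R,7E)-8-iodo-5-methyl-6-[(1S)-1-(triethylsilyloxy)ethyl]octa-2,7-dienal, via iodo aldehyde 13 (not isolated)
Conditions: Dess–Martin periodinane, pyridine, CH2Cl2, rt; then Ph3P=CHCHO, 40 °C
Reagents that add atoms: (triphenylphosphoranylidene)acetaldehyde, O=CC=P(c1ccccc1)(c1ccccc1)c1ccccc1
Why: One-pot oxidation and Wittig reaction with the stabilised ylide gives the E-enal, the unhindered saturated aldehyde reacting much faster than the product enal.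

Step 8
Reactants: 14 (2E,5R,6R,7E)-8-iodo-5-methyl-6-[(1S)-1-(triethylsilyloxy)ethyl]octa-2,7-dienal; 15 2-[(1E)-buta-1,3-dien-1-yl]-4,4,5,5-tetramethyl-1,3,2-dioxaborolane
Product: 16 (2E,5R,6R,7E,9E)-5-methyl-6-[(1S)-1-(triethylsilyloxy)ethyl]dodeca-2,7,9,11-tetraenal
Conditions: Pd(PPh3)4 (5 mol%), TlOEt, THF/H2O, rt, dark
Reagents that add atoms: none
Why: Suzuki–Miyaura coupling joins the two alkenyl partners with retention of both geometries, and the thallium base makes it fast at room temperature so the trienal does not cyclise thermally.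

Step 9
Reactants: 16 (2E,5R,6R,7E,9E)-5-methyl-6-[(1S)-1-(triethylsilyloxy)ethyl]dodeca-2,7,9,11-tetraenal
Product: 17 (1R,2R,3aS,4R,5S,7aR)-5-ethenyl-2-methyl-1-[(1S)-1-(triethylsilyloxy)ethyl]-2,3,3a,4,5,7a-hexahydro-1H-indene-4-carbaldehyde
Conditions: Me2AlCl (1.1 equiv), CH2Cl2, −78 → −20 °C
Reagents that add atoms: none
Why: Lewis-acid-promoted intramolecular Diels–Alder reaction forms rings A and B, the endo (formyl) transition state of the E,E,E-triene giving the trans ring fusion and the cis formyl/vinyl pair, while the dienophile adds to the diene face anti to the bulky silyloxyethyl group, which sits pseudo-equatorial on the forming five-membered ring.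

Step 10
Reactants: 17 trans-hydrindene aldehyde (name as in step 9); 18 S-ethyl prop-2-enethioate
Product: 19 S-ethyl (E)-3-{4-formyl-2-methyl-1-[(1S)-1-(triethylsilyloxy)ethyl]-2,3,3a,4,5,7a-hexahydro-1H-inden-5-yl}prop-2-enethioate
Conditions: second-generation Hoveyda–Grubbs catalyst RuCl2(H2IMes)(=CH-C6H4-2-OiPr) (5 mol%), 18 (3 equiv), CH2Cl2, 40 °C
Reagents that add atoms: none
Why: Cross-metathesis of the terminal vinyl group with the electron-poor thioacrylate is E-selective and leaves the ring alkene and the aldehyde alone.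

Step 11
Reactants: 19 enethioate aldehyde (name as in step 10)
Product: 20 S-ethyl (E)-3-{2-methyl-4-[(E)-3-oxoprop-1-enyl]-1-[(1S)-1-(triethylsilyloxy)ethyl]-2,3,3a,4,5,7a-hexahydro-1H-inden-5-yl}prop-2-enethioate
Conditions: Ph3P=CHCHO, toluene, 80 °C
Reagents that add atoms: (triphenylphosphoranylidene)acetaldehyde, O=CC=P(c1ccccc1)(c1ccccc1)c1ccccc1
Why: Wittig reaction of the stabilised ylide gives the E-enal and does not touch the thioester; the formyl-bearing ring carbon is already in its equatorial, stable configuration.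

Step 12
Reactants: 20 enal enethioate (name as in step 11)
Product: 21 S-ethyl 2-{7-formyl-2-methyl-3-[(1S)-1-(triethylsilyloxy)ethyl]-1,2,3,3a,5a,6,7,8,8a,8b-decahydro-as-indacen-6-yl}ethanethioate
Conditions: Hantzsch ester (1.2 equiv), Bn2NH2+ CF3CO2− (20 mol%), dioxane, rt → 40 °C
Reagents that add atoms: none
Why: Organocatalytic reductive Michael cyclisation, in which the iminium ion of the enal takes hydride at its β-carbon and the resulting enamine adds 5-exo to the enethioate to close ring C; the acceptor reacts with its allylic C–H eclipsed (1,3-allylic strain) so the thioester arm ends cis to the adjacent ring-fusion hydrogen, and the epimerisable formyl carbon settles trans to that arm.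

Step 13
Reactants: 21 tricyclic aldehyde thioester (name as in step 12); 22 diethyl [(2,2-dimethyl-4-oxo-4H-1,3-dioxin-6-yl)methyl]phosphonate
Product: 23 S-ethyl 2-{7-[(E)-2-(2,2-dimethyl-4-oxo-4H-1,3-dioxin-6-yl)ethenyl]-2-methyl-3-[(1S)-1-(triethylsilyloxy)ethyl]-1,2,3,3a,5a,6,7,8,8a,8b-decahydro-as-indacen-6-yl}ethanethioate
Conditions: KN(SiMe3)2, THF, −78 → 0 °C
Reagents that add atoms: none
Why: Horner–Wadsworth–Emmons reaction of the vinylogous phosphonate anion gives the E-alkenyl dioxinone (a masked acylketene) and is too mild to attack the thioester.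

Step 14
Reactants: 23 dienyl dioxinone thioester (name as in step 13)
Product: 24 6-[(E)-2-{2-methyl-6-(2-oxoethyl)-3-[(1S)-1-(triethylsilyloxy)ethyl]-1,2,3,3a,5a,6,7,8,8a,8b-decahydro-as-indacen-7-yl}ethenyl]-2,2-dimethyl-4H-1,3-dioxin-4-one
Conditions: Et3SiH, Pd/C (10 mol%), acetone, rt
Reagents that add atoms: none
Why: Fukuyama reduction turns the thioester into the aldehyde chemoselectively, leaving the dioxinone, the silyl ether and the alkenes.

Step 15
Reactants: 25 tert-butyl bromoacetate; 26 diphenyl phosphite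
Product: 27 tert-butyl (diphenoxyphosphoryl)acetate
Conditions: Et3N, CH2Cl2, 0 °C → rt
Reagents that add atoms: none
Why: Michaelis–Becker-type P-alkylation of the phosphite gives the diaryl phosphonoacetate needed for Z-selective olefination.

Step 16
Reactants: 24 dienyl dioxinone aldehyde (name as in step 14); 27 tert-butyl (diphenoxyphosphoryl)acetate
Product: 28 tert-butyl (Z)-4-{7-[(E)-2-(2,2-dimethyl-4-oxo-4H-1,3-dioxin-6-yl)ethenyl]-2-methyl-3-[(1S)-1-(triethylsilyloxy)ethyl]-1,2,3,3a,5a,6,7,8,8a,8b-decahydro-as-indacen-6-yl}but-2-enoate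
Conditions: NaH, THF, −78 → −20 °C
Reagents that add atoms: none
Why: Ando variant of the Horner–Wadsworth–Emmons reaction, where fast elimination from the kinetic adduct of the diaryl phosphonate gives the Z-enoate.

Step 17
Reactants: 28 Z-enoate tert-butyl ester (name as in step 16)
Product: 29 (Z)-4-{7-[(E)-2-(2,2-dimethyl-4-oxo-4H-1,3-dioxin-6-yl)ethenyl]-3-[(1S)-1-hydroxyethyl]-2-methyl-1,2,3,3a,5a,6,7,8,8a,8b-decahydro-as-indacen-6-yl}but-2-enoic acid
Conditions: CF3CO2H/CH2Cl2 (1:4), 0 °C → rt; then aq NaHCO3, THF, 0 °C; pH 4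
Reagents that add atoms: none
Why: Acidolysis removes the tert-butyl ester and the triethylsilyl ether together, while the dioxinone (itself made under such acidic conditions) and the Z-enoate survive.

Step 18
Reactants: 30 Nα-Boc-Nδ-Cbz-L-ornithine
Product: 31 methyl Nα-Boc-Nδ-Cbz-L-ornithinate
Conditions: CH3I, K2CO3, DMF, rt
Reagents that add atoms: iodomethane, CI
Why: O-alkylation of the carboxylate gives the methyl ester without racemisation or carbamate alkylation.

Step 19
Reactants: 31 methyl Nα-Boc-Nδ-Cbz-L-ornithinate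
Product: 32 methyl Nα-Boc-L-ornithinate
Conditions: H2 (1 atm), Pd/C, MeOH, rt; used at once
Reagents that add atoms: none
Why: Hydrogenolysis removes only the benzyl carbamate, and immediate use of the free δ-amine avoids δ-lactam formation.

Step 20
Reactants: 29 hydroxy Z-enoic acid (name as in step 17); 32 methyl Nα-Boc-L-ornithinate
Product: 34 methyl Nα-Boc-Nδ-acyl-L-ornithinate (acyl = the (Z)-but-2-enoyl group of 29), via benzotriazolyl ester 33 (not isolated)
Conditions: EDC·HCl, HOBt, iPr2NEt, CH2Cl2/DMF, 0 °C → rt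
Reagents that add atoms: 1-hydroxybenzotriazole, On1nnc2ccccc12 (its atoms stay only in 33)
Why: Carbodiimide amide coupling acylates the primary δ-amine much faster than the hindered secondary alcohol and keeps the Z geometry.

Step 21
Reactants: 34 seco amide (name as in step 20)
Product: 35 methyl Nδ-acyl-L-ornithinate with free α-amine (acyl as in 34)
Conditions: CF3CO2H/CH2Cl2 (1:4), 0 °C; then aq NaHCO3
Reagents that add atoms: none
Why: Boc acidolysis frees the α-amine while the dioxinone, the enamide and the methyl ester are stable.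

Step 22
Reactants: 35 seco amino ester (name as in step 21)
Product: 37 macrocyclic β-keto lactam methyl ester (16-membered ring; alcohol free), via acylketene 36 (not isolated)
Conditions: toluene (0.5 mM, slow addition), 110 °C
Reagents that add atoms: none
Why: Thermal retro-[4+2] loss of acetone from the dioxinone gives an acylketene that the α-amine traps intramolecularly (acylketene macrolactamisation) under high dilution, far faster than the remote hindered alcohol could.

Step 23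
Reactants: 37 macrocyclic β-keto lactam methyl ester
Product: 38 the target with a (1S)-1-hydroxyethyl group in place of acetyl
Conditions: KOtBu, tBuOH/THF, rt, 15 min; then aq HCl to pH 3
Reagents that add atoms: none
Why: Lacey–Dieckmann cyclisation of the β-keto amide enolate onto the methyl ester gives the 3-acyltetramic acid, and the short reaction time keeps the ornithine-derived stereocentre.

Step 24
Reactants: 38 hydroxyethyl tetramic acid macrolactam
Product: 39 target CNP0320820.1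
Conditions: Dess–Martin periodinane (1.3 equiv), CH2Cl2, 0 °C → rt, no base
Reagents that add atoms: none
Why: Dess–Martin oxidation of the only secondary alcohol gives the methyl ketone under non-basic conditions, so the adjacent ring stereocentre is not epimerised.

**Compound list**

1 | ethyl (3S)-3-hydroxybutanoate | C[C@H](O)CC(=O)OCC | starting material
2 | (2Z)-but-2-en-1-ol | C/C=C\CO | starting material
3 | (2Z)-but-2-en-1-yl (3S)-3-hydroxybutanoate | C[C@H](O)CC(=O)OC/C=C\C | intermediate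
4 | chelated dilithium enolate alkoxide of 3 (enolate oxygen cis to the carbinol carbon) | C[C@H](O[Li])/C=C(\O[Li])OC/C=C\C | intermediate
5 | dilithium (2S,3R)-3-methyl-2-[(1S)-1-oxidoethyl]pent-4-enoate | C[C@H](O[Li])[C@H]([C@H](C)C=C)C(=O)O[Li] | intermediate
6 | triethylsilyl (2S,3R)-3-methyl-2-[(1S)-1-(triethylsilyloxy)ethyl]pent-4-enoate | C[C@H](O[Si](CC)(CC)CC)[C@H]([C@H](C)C=C)C(=O)O[Si](CC)(CC)CC | intermediate
7 | (2S,3R)-3-methyl-2-[(1S)-1-(triethylsilyloxy)ethyl]pent-4-enoic acid | C[C@H](O[Si](CC)(CC)CC)[C@H]([C@H](C)C=C)C(=O)O | intermediate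
8 | (2R,3R)-3-methyl-2-[(1S)-1-(triethylsilyloxy)ethyl]pent-4-en-1-ol | C[C@H](O[Si](CC)(CC)CC)[C@H]([C@H](C)C=C)CO | intermediate
9 | (2S,3R)-3-methyl-2-[(1S)-1-(triethylsilyloxy)ethyl]pent-4-enal | C[C@H](O[Si](CC)(CC)CC)[C@H]([C@H](C)C=C)C=O | intermediate
10 | (1E,3R,4R)-1-iodo-4-methyl-3-[(1S)-1-(triethylsilyloxy)ethyl]hexa-1,5-diene | C[C@H](O[Si](CC)(CC)CC)[C@H]([C@H](C)C=C)/C=C/I | intermediate
11 | 9-[(3R,4R,5E)-6-iodo-3-methyl-4-[(1S)-1-(triethylsilyloxy)ethyl]hex-5-enyl]-9-borabicyclo[3.3.1]nonane | C[C@H](O[Si](CC)(CC)CC)[C@H]([C@H](C)CCB1C2CCCC1CCC2)/C=C/I | intermediate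
12 | (3R,4R,5E)-6-iodo-3-methyl-4-[(1S)-1-(triethylsilyloxy)ethyl]hex-5-en-1-ol | C[C@H](O[Si](CC)(CC)CC)[C@H]([C@H](C)CCO)/C=C/I | intermediate
13 | (3R,4R,5E)-6-iodo-3-methyl-4-[(1S)-1-(triethylsilyloxy)ethyl]hex-5-enal | C[C@H](O[Si](CC)(CC)CC)[C@H]([C@H](C)CC=O)/C=C/I | intermediate
14 | (2E,5R,6R,7E)-8-iodo-5-methyl-6-[(1S)-1-(triethylsilyloxy)ethyl]octa-2,7-dienal | C[C@H](O[Si](CC)(CC)CC)[C@H]([C@H](C)C/C=C/C=O)/C=C/I | intermediate
15 | 2-[(1E)-buta-1,3-dien-1-yl]-4,4,5,5-tetramethyl-1,3,2-dioxaborolane | C=C/C=C/B1OC(C)(C)C(C)(C)O1 | starting material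
16 | (2E,5R,6R,7E,9E)-5-methyl-6-[(1S)-1-(triethylsilyloxy)ethyl]dodeca-2,7,9,11-tetraenal | C[C@H](O[Si](CC)(CC)CC)[C@H]([C@H](C)C/C=C/C=O)/C=C/C=C/C=C | intermediate
17 | (1R,2R,3aS,4R,5S,7aR)-5-ethenyl-2-methyl-1-[(1S)-1-(triethylsilyloxy)ethyl]-2,3,3a,4,5,7a-hexahydro-1H-indene-4-carbaldehyde (trans-fused; formyl and vinyl cis) | C[C@H](O[Si](CC)(CC)CC)[C@H]1[C@@H]2C=C[C@H](C=C)[C@H](C=O)[C@H]2C[C@H]1C | intermediate
18 | S-ethyl prop-2-enethioate | C=CC(=O)SCC | starting material
19 | S-ethyl (E)-3-{4-formyl-2-methyl-1-[(1S)-1-(triethylsilyloxy)ethyl]-2,3,3a,4,5,7a-hexahydro-1H-inden-5-yl}prop-2-enethioate (ring configuration as in 17) | C[C@H](O[Si](CC)(CC)CC)[C@H]1[C@@H]2C=C[C@H](/C=C/C(=O)SCC)[C@H](C=O)[C@H]2C[C@H]1C | intermediate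
20 | S-ethyl (E)-3-{2-methyl-4-[(E)-3-oxoprop-1-enyl]-1-[(1S)-1-(triethylsilyloxy)ethyl]-2,3,3a,4,5,7a-hexahydro-1H-inden-5-yl}prop-2-enethioate (ring configuration as in 17) | C[C@H](O[Si](CC)(CC)CC)[C@H]1[C@@H]2C=C[C@H](/C=C/C(=O)SCC)[C@H](/C=C/C=O)[C@H]2C[C@H]1C | intermediate
21 | S-ethyl 2-{7-formyl-2-methyl-3-[(1S)-1-(triethylsilyloxy)ethyl]-1,2,3,3a,5a,6,7,8,8a,8b-decahydro-as-indacen-6-yl}ethanethioate (trans-anti-cis core; 6-arm cis to H-5a; 6,7-trans) | C[C@H](O[Si](CC)(CC)CC)[C@H]1[C@@H]2C=C[C@@H]3[C@@H](CC(=O)SCC)[C@H](C=O)C[C@@H]3[C@H]2C[C@H]1C | intermediate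
22 | diethyl [(2,2-dimethyl-4-oxo-4H-1,3-dioxin-6-yl)methyl]phosphonate | CCOP(=O)(CC1=CC(=O)OC(C)(C)O1)OCC | starting material
23 | 21 with the formyl group replaced by (E)-2-(2,2-dimethyl-4-oxo-4H-1,3-dioxin-6-yl)ethenyl | C[C@H](O[Si](CC)(CC)CC)[C@H]1[C@@H]2C=C[C@@H]3[C@@H](CC(=O)SCC)[C@H](/C=C/C4=CC(=O)OC(C)(C)O4)C[C@@H]3[C@H]2C[C@H]1C | intermediate
24 | 23 with the CH2C(O)SEt arm reduced to CH2CHO | C[C@H](O[Si](CC)(CC)CC)[C@H]1[C@@H]2C=C[C@@H]3[C@@H](CC=O)[C@H](/C=C/C4=CC(=O)OC(C)(C)O4)C[C@@H]3[C@H]2C[C@H]1C | intermediate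
25 | tert-butyl bromoacetate | CC(C)(C)OC(=O)CBr | starting material
26 | diphenyl phosphite | O=[PH](Oc1ccccc1)Oc1ccccc1 | starting material
27 | tert-butyl (diphenoxyphosphoryl)acetate | CC(C)(C)OC(=O)CP(=O)(Oc1ccccc1)Oc1ccccc1 | intermediate
28 | 24 with the CH2CHO arm extended to the (Z)-but-2-enoic acid tert-butyl ester | C[C@H](O[Si](CC)(CC)CC)[C@H]1[C@@H]2C=C[C@@H]3[C@@H](C/C=C\C(=O)OC(C)(C)C)[C@H](/C=C/C4=CC(=O)OC(C)(C)O4)C[C@@H]3[C@H]2C[C@H]1C | intermediate
29 | 28 with free carboxylic acid and free (1S)-1-hydroxyethyl group | C[C@H](O)[C@H]1[C@@H]2C=C[C@@H]3[C@@H](C/C=C\C(=O)O)[C@H](/C=C/C4=CC(=O)OC(C)(C)O4)C[C@@H]3[C@H]2C[C@H]1C | intermediate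
30 | Nα-Boc-Nδ-Cbz-L-ornithine | CC(C)(C)OC(=O)N[C@@H](CCCNC(=O)OCc1ccccc1)C(=O)O | starting material
31 | methyl Nα-Boc-Nδ-Cbz-L-ornithinate | CC(C)(C)OC(=O)N[C@@H](CCCNC(=O)OCc1ccccc1)C(=O)OC | intermediate
32 | methyl Nα-Boc-L-ornithinate | CC(C)(C)OC(=O)N[C@@H](CCCN)C(=O)OC | intermediate
33 | benzotriazol-1-yl ester of 29 | C[C@H](O)[C@H]1[C@@H]2C=C[C@@H]3[C@@H](C/C=C\C(=O)On4nnc5ccccc45)[C@H](/C=C/C4=CC(=O)OC(C)(C)O4)C[C@@H]3[C@H]2C[C@H]1C | intermediate
34 | amide of 29 with the δ-amine of methyl Nα-Boc-L-ornithinate | C[C@H](O)[C@H]1[C@@H]2C=C[C@@H]3[C@@H](C/C=C\C(=O)NCCC[C@H](NC(=O)OC(C)(C)C)C(=O)OC)[C@H](/C=C/C4=CC(=O)OC(C)(C)O4)C[C@@H]3[C@H]2C[C@H]1C | intermediate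
35 | 34 with free α-amine | C[C@H](O)[C@H]1[C@@H]2C=C[C@@H]3[C@@H](C/C=C\C(=O)NCCC[C@H](N)C(=O)OC)[C@H](/C=C/C4=CC(=O)OC(C)(C)O4)C[C@@H]3[C@H]2C[C@H]1C | intermediate
36 | acylketene from 35 (dioxinone opened to C(=O)CH=C=O) | C[C@H](O)[C@H]1[C@@H]2C=C[C@@H]3[C@@H](C/C=C\C(=O)NCCC[C@H](N)C(=O)OC)[C@H](/C=C/C(=O)C=C=O)C[C@@H]3[C@H]2C[C@H]1C | intermediate
37 | macrocyclic β-keto lactam methyl ester (16-membered ring) | C[C@H](O)[C@H]1[C@@H]2C=C[C@@H]3[C@H]4C/C=C\C(=O)NCCC[C@@H](C(=O)OC)NC(=O)CC(=O)/C=C/[C@@H]4C[C@@H]3[C@H]2C[C@H]1C | intermediate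
38 | target with (1S)-1-hydroxyethyl in place of acetyl | C[C@H](O)[C@H]1[C@@H]2C=C[C@@H]3[C@H]4C/C=C\C(=O)NCCC[C@@H]5NC(=O)C(=C5O)C(=O)/C=C/[C@@H]4C[C@@H]3[C@H]2C[C@H]1C | intermediate
39 | CNP0320820.1 | CC(=O)[C@H]1[C@@H]2C=C[C@@H]3[C@H]4C/C=C\C(=O)NCCC[C@@H]5NC(=O)C(=C5O)C(=O)/C=C/[C@@H]4C[C@@H]3[C@H]2C[C@H]1C | target

**Totals**

Total step count: 24. Longest linear sequence: 21 steps (steps 1–14, 16, 17 and 20–24, from 1 to 39).

**Three steps most likely to fail**

Step 9, the intramolecular Diels–Alder reaction, could give the wrong diene face or some cis-fused product because control rests on the substrate alone. The fallback sets out from 12 and adds auxiliary control. Compound 12 is oxidised with Dess–Martin periodinane and, in the same flask, condensed with diethyl {2-[(4S)-4-benzyl-2-oxo-1,3-oxazolidin-3-yl]-2-oxoethyl}phosphonate (LiCl, iPr2NEt, MeCN) to give the N-enoyl oxazolidinone vinyl iodide F1. Suzuki coupling with 15 (Pd(PPh3)4, TlOEt) gives the triene imide F2. Me2AlCl in CH2Cl2 at −30 °C then brings about the chelate-controlled cycloaddition on the face away from the benzyl group, which is the face the route needs, giving the cycloadduct imide F3. LiBH4 removes the auxiliary to give the primary alcohol F4, and Dess–Martin oxidation comes back to the route at 17.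

Step 12, the reductive Michael cyclisation, may stop after the hydride transfer because the enamine is too weak a nucleophile for the enethioate. The fallback sets out from 20. The same Hantzsch ester and ammonium salt at 0–20 °C give the saturated aldehyde F5. Me3SiCl, Et3N and NaI in MeCN convert it into the trimethylsilyl enol ether F6. BF3·OEt2 in CH2Cl2 at −78 °C then closes ring C by an intramolecular Mukaiyama–Michael addition, and aqueous work-up comes back to the route at 21.

Step 24, the final oxidation, may be spoiled by reaction of the periodinane with the enolised tetramic acid. The fallback sets out from 37 and changes the order of events. Dess–Martin oxidation at the β-keto lactam stage gives the keto macrolactam F7, and a short Lacey–Dieckmann closure (KOtBu, tBuOH, rt, under 10 min to limit epimerisation next to the ketone) comes back to the route at 39.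

**Further compounds**

F1 | step 9 | (4S)-4-benzyl-3-[(2E,5R,6R,7E)-8-iodo-5-methyl-6-[(1S)-1-(triethylsilyloxy)ethyl]octa-2,7-dienoyl]-1,3-oxazolidin-2-one | C[C@H](O[Si](CC)(CC)CC)[C@H]([C@H](C)C/C=C/C(=O)N1[C@@H](Cc2ccccc2)COC1=O)/C=C/I
F2 | step 9 | (4S)-4-benzyl-3-[(2E,5R,6R,7E,9E)-5-methyl-6-[(1S)-1-(triethylsilyloxy)ethyl]dodeca-2,7,9,11-tetraenoyl]-1,3-oxazolidin-2-one | C[C@H](O[Si](CC)(CC)CC)[C@H]([C@H](C)C/C=C/C(=O)N1[C@@H](Cc2ccccc2)COC1=O)/C=C/C=C/C=C
F3 | step 9 | (4S)-4-benzyl-3-({5-ethenyl-2-methyl-1-[(1S)-1-(triethylsilyloxy)ethyl]-2,3,3a,4,5,7a-hexahydro-1H-inden-4-yl}carbonyl)-1,3-oxazolidin-2-one (ring configuration as in 17) | C[C@H](O[Si](CC)(CC)CC)[C@H]1[C@@H]2C=C[C@H](C=C)[C@H](C(=O)N3[C@@H](Cc4ccccc4)COC3=O)[C@H]2C[C@H]1C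
F4 | step 9 | {5-ethenyl-2-methyl-1-[(1S)-1-(triethylsilyloxy)ethyl]-2,3,3a,4,5,7a-hexahydro-1H-inden-4-yl}methanol (ring configuration as in 17) | C[C@H](O[Si](CC)(CC)CC)[C@H]1[C@@H]2C=C[C@H](C=C)[C@H](CO)[C@H]2C[C@H]1C
F5 | step 12 | S-ethyl (E)-3-{2-methyl-4-(3-oxopropyl)-1-[(1S)-1-(triethylsilyloxy)ethyl]-2,3,3a,4,5,7a-hexahydro-1H-inden-5-yl}prop-2-enethioate (ring configuration as in 17) | C[C@H](O[Si](CC)(CC)CC)[C@H]1[C@@H]2C=C[C@H](/C=C/C(=O)SCC)[C@H](CCC=O)[C@H]2C[C@H]1C
F6 | step 12 | trimethylsilyl enol ether of F5 (E/Z mixture at the enol ether) | C[C@H](O[Si](CC)(CC)CC)[C@H]1[C@@H]2C=C[C@H](/C=C/C(=O)SCC)[C@H](CC=CO[Si](C)(C)C)[C@H]2C[C@H]1C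
F7 | step 24 | keto macrolactam methyl ester (37 with acetyl in place of 1-hydroxyethyl) | CC(=O)[C@H]1[C@@H]2C=C[C@@H]3[C@H]4C/C=C\C(=O)NCCC[C@@H](C(=O)OC)NC(=O)CC(=O)/C=C/[C@@H]4C[C@@H]3[C@H]2C[C@H]1C
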